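**Retrosynthetic overview**

- The target is a 2-hydroxy-4-methoxybenzophenone (ring A with the 4-hydroxybenzoyl ring B) whose ring A carries at C5 a three-carbon chain ending in ring C, a para-alkylphenol. The strategy rests on ring C: its O-bearing C1 and chain-bearing C4 are 1,4 to each other. C4 and C3 can come from C2 and C1 of a 5-arylpentanal; C5, C6, C1, C2 and the oxygen come from methyl vinyl ketone.
- Last disconnections: the two benzyl ethers, then the phenol back to a 4-substituted cyclohex-2-enone (dehydrogenation retron).
- Ring C: the C4–C5 bond (Michael addition) and the C2=C3 bond (aldol condensation) lead back to the 5-arylpentanal and methyl vinyl ketone.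
- The aldehyde chain is attached to ring A by B-alkyl Suzuki coupling of a bromo benzophenone with a hydroborated butenyl dioxolane. The benzophenone comes from aryl Grignard addition to an O-benzyl bromosalicylaldehyde and oxidation.
- Ring order: rings A and B are bought as arenes; ring C is the only ring built (step 6) and is aromatised in step 7. The target is achiral; the one stereocentre made in step 6 is racemic and disappears in step 7.

Key step: step 6

**Route**

Step 1
Reactants: 1 5-bromo-2-hydroxy-4-methoxybenzaldehyde
Product: 2 2-(benzyloxy)-5-bromo-4-methoxybenzaldehyde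
Conditions: BnBr (1.2 equiv), K2CO3 (2 equiv), DMF, 60 °C
Reagents that add atoms: benzyl bromide, BrCc1ccccc1
Why: Williamson ether synthesis; the acidic salicylaldehyde phenol is deprotonated by K2CO3 and O-benzylated, which masks it before the organomagnesium step.

Step 2
Reactants: 2 2-(benzyloxy)-5-bromo-4-methoxybenzaldehyde; 3 1-(benzyloxy)-4-bromobenzene
Product: 5 [2-(benzyloxy)-5-bromo-4-methoxyphenyl][4-(benzyloxy)phenyl]methanol (racemic), via arylmagnesium bromide 4 (not isolated)
Conditions: 3, Mg turnings, I2 (cat.), THF, reflux; then 2, THF, −20 to 0 °C; aq NH4Cl work-up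
Reagents that add atoms: none
Why: Grignard formation and 1,2-addition to the aldehyde, which at low temperature should be far faster than bromine–magnesium exchange at the aryl bromide of 2; the carbinol centre forms racemic and is removed in step 3.

Step 3
Reactants: 5 [2-(benzyloxy)-5-bromo-4-methoxyphenyl][4-(benzyloxy)phenyl]methanol
Product: 6 [2-(benzyloxy)-5-bromo-4-methoxyphenyl][4-(benzyloxy)phenyl]methanone
Conditions: activated MnO2 (excess), CH2Cl2, rt
Reagents that add atoms: none
Why: MnO2 oxidation of a doubly benzylic alcohol to the diaryl ketone, which should leave the aryl bromide and both benzyl ethers untouched.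

Step 4
Reactants: 6 [2-(benzyloxy)-5-bromo-4-methoxyphenyl][4-(benzyloxy)phenyl]methanone; 7 2-(but-3-en-1-yl)-1,3-dioxolane
Product: 9 [2-(benzyloxy)-5-[4-(1,3-dioxolan-2-yl)butyl]-4-methoxyphenyl][4-(benzyloxy)phenyl]methanone, via B-alkyl-9-borabicyclononane 8 (not isolated)
Conditions: 7 (1.6 equiv), 9-borabicyclo[3.3.1]nonane (9-BBN-H, 1.5 equiv), THF, 0 °C to rt; then 6, Pd(dppf)Cl2 (5 mol %), 3 M aq K3PO4, THF/DMF, 70 °C
Reagents that add atoms: none
Why: anti-Markovnikov hydroboration followed by B-alkyl Suzuki–Miyaura coupling; the alkene is kept in slight excess so that no B–H remains to reduce the ketone, and the bidentate dppf ligand should suppress β-hydride elimination of the alkylpalladium intermediate.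

Step 5
Reactants: 9 [2-(benzyloxy)-5-[4-(1,3-dioxolan-2-yl)butyl]-4-methoxyphenyl][4-(benzyloxy)phenyl]methanone
Product: 10 5-[4-(benzyloxy)-5-(4-(benzyloxy)benzoyl)-2-methoxyphenyl]pentanal
Conditions: 2 M aq HCl, THF, rt; aldehyde used promptly
Reagents that add atoms: water, O
Why: acid-catalysed acetal hydrolysis; benzyl ethers, the aryl methyl ether and the diaryl ketone are inert to dilute aqueous acid.

Step 6
Reactants: 10 5-[4-(benzyloxy)-5-(4-(benzyloxy)benzoyl)-2-methoxyphenyl]pentanal; 11 methyl vinyl ketone
Product: 14 racemic 4-{3-[4-(benzyloxy)-5-(4-(benzyloxy)benzoyl)-2-methoxyphenyl]propyl}cyclohex-2-en-1-one, via keto aldehyde 12 (not isolated), via aldol 13 (not isolated)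
Conditions: 11 (1.5 equiv), Et2NH (0.3 equiv), THF, rt; then 0.1 M aq KOH, n-Bu4NOH (cat.), THF/Et2O, reflux
Reagents that add atoms: none
Why: Diethylamine should convert the aldehyde reversibly into its enamine, whose α-carbon adds to the β-carbon of methyl vinyl ketone, and hydrolysis releases the 2-substituted 5-oxohexanal 12 and the amine. Under KOH the methyl ketone enolate of 12 attacks the formyl carbon to give aldol 13, which loses water to the conjugated enone 14; the closest known reaction type is the amine-catalysed Michael addition of aldehydes to methyl vinyl ketone with base-mediated aldol condensation, a Robinson-type annulation giving 4-substituted cyclohex-2-enones. Ring C closes in a 6-(enolendo)-exo-trig aldol, since the enolate C=C of the methyl ketone lies inside the forming ring and the formyl C=O outside it. The one new stereocentre, C4 of the enone, is not controlled and forms racemic, which does not matter because it becomes sp2 in step 7. The step needs Michael addition before any aldol so that chain and oxygen end up 1,4: enamine activation makes the aldehyde α-carbon the only soft nucleophile, and the α-branched adduct 12 forms an enamine only slowly, which should limit double addition. The aldol is regiochemically unambiguous because any other enolate/carbonyl pairing in 12 would close a four-membered ring, and the benzophenone carbonyl cannot enolise and is too hindered and electron-rich to act as acceptor.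

Step 7
Reactants: 14 racemic 4-{3-[4-(benzyloxy)-5-(4-(benzyloxy)benzoyl)-2-methoxyphenyl]propyl}cyclohex-2-en-1-one
Product: 16 [2-(benzyloxy)-5-[3-(4-hydroxyphenyl)propyl]-4-methoxyphenyl][4-(benzyloxy)phenyl]methanone, via dienone 15 (not isolated)
Conditions: Pd(OCOCF3)2 (5 mol %), 2-(dimethylamino)pyridine (10 mol %), TsOH·H2O (20 mol %), O2 (1 atm), DMSO, 80 °C
Reagents that add atoms: none
Why: palladium-catalysed aerobic dehydrogenation of a cyclohexenone, in which a divalent palladium enolate at C6 should undergo β-hydride elimination towards C5 to give dienone 15, which tautomerises irreversibly to the phenol while O2 reoxidises the palladium hydride; because the carbonyl is 1,4 to the chain-bearing carbon only the para-alkylphenol can result.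

Step 8
Reactants: 16 [2-(benzyloxy)-5-[3-(4-hydroxyphenyl)propyl]-4-methoxyphenyl][4-(benzyloxy)phenyl]methanone
Product: 17 [2-hydroxy-5-[3-(4-hydroxyphenyl)propyl]-4-methoxyphenyl](4-hydroxyphenyl)methanone (CNP0209225.0)
Conditions: H2 (1 atm), 10% Pd/C, EtOAc, rt; stopped as soon as both benzyl groups are gone
Reagents that add atoms: none
Why: catalytic hydrogenolysis of two benzyl aryl ethers; under neutral conditions at 1 atm the diaryl ketone, deactivated after debenzylation by the hydrogen-bonded ortho-hydroxyl and the para-hydroxyl donor, should be reduced much more slowly than the O–benzyl bonds are cleaved.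

**Compound list**

1 | 5-bromo-2-hydroxy-4-methoxybenzaldehyde | COc1cc(O)c(C=O)cc1Br | starting material
2 | 2-(benzyloxy)-5-bromo-4-methoxybenzaldehyde | COc1cc(OCc2ccccc2)c(C=O)cc1Br | intermediate
3 | 1-(benzyloxy)-4-bromobenzene | Brc1ccc(OCc2ccccc2)cc1 | starting material
4 | 4-(benzyloxy)phenylmagnesium bromide | Br[Mg]c1ccc(OCc2ccccc2)cc1 | intermediate (not isolated)
5 | [2-(benzyloxy)-5-bromo-4-methoxyphenyl][4-(benzyloxy)phenyl]methanol, racemic | COc1cc(OCc2ccccc2)c(C(O)c2ccc(OCc3ccccc3)cc2)cc1Br | intermediate
6 | [2-(benzyloxy)-5-bromo-4-methoxyphenyl][4-(benzyloxy)phenyl]methanone | COc1cc(OCc2ccccc2)c(C(=O)c2ccc(OCc3ccccc3)cc2)cc1Br | intermediate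
7 | 2-(but-3-en-1-yl)-1,3-dioxolane | C=CCCC1OCCO1 | starting material
8 | 9-[4-(1,3-dioxolan-2-yl)butyl]-9-borabicyclo[3.3.1]nonane | C1COC(CCCCB2C3CCCC2CCC3)O1 | intermediate (not isolated)
9 | [2-(benzyloxy)-5-[4-(1,3-dioxolan-2-yl)butyl]-4-methoxyphenyl][4-(benzyloxy)phenyl]methanone | COc1cc(OCc2ccccc2)c(C(=O)c2ccc(OCc3ccccc3)cc2)cc1CCCCC1OCCO1 | intermediate
10 | 5-[4-(benzyloxy)-5-(4-(benzyloxy)benzoyl)-2-methoxyphenyl]pentanal | O=CCCCCc1cc(C(=O)c2ccc(OCc3ccccc3)cc2)c(OCc2ccccc2)cc1OC | intermediate
11 | methyl vinyl ketone (but-3-en-2-one) | C=CC(C)=O | starting material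
12 | 2-{3-[4-(benzyloxy)-5-(4-(benzyloxy)benzoyl)-2-methoxyphenyl]propyl}-5-oxohexanal, racemic | CC(=O)CCC(C=O)CCCc1cc(C(=O)c2ccc(OCc3ccccc3)cc2)c(OCc2ccccc2)cc1OC | intermediate (not isolated)
13 | 4-{3-[4-(benzyloxy)-5-(4-(benzyloxy)benzoyl)-2-methoxyphenyl]propyl}-3-hydroxycyclohexan-1-one, mixture of diastereomers | O=C1CC(O)C(CCCc2cc(C(=O)c3ccc(OCc4ccccc4)cc3)c(OCc3ccccc3)cc2OC)CC1 | intermediate (not isolated)
14 | 4-{3-[4-(benzyloxy)-5-(4-(benzyloxy)benzoyl)-2-methoxyphenyl]propyl}cyclohex-2-en-1-one, racemic | O=C1C=CC(CCCc2cc(C(=O)c3ccc(OCc4ccccc4)cc3)c(OCc3ccccc3)cc2OC)CC1 | intermediate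
15 | 4-{3-[4-(benzyloxy)-5-(4-(benzyloxy)benzoyl)-2-methoxyphenyl]propyl}cyclohexa-2,5-dien-1-one | O=C1C=CC(CCCc2cc(C(=O)c3ccc(OCc4ccccc4)cc3)c(OCc3ccccc3)cc2OC)C=C1 | intermediate (not isolated)
16 | [2-(benzyloxy)-5-[3-(4-hydroxyphenyl)propyl]-4-methoxyphenyl][4-(benzyloxy)phenyl]methanone | COc1cc(OCc2ccccc2)c(C(=O)c2ccc(OCc3ccccc3)cc2)cc1CCCc1ccc(O)cc1 | intermediate
17 | [2-hydroxy-5-[3-(4-hydroxyphenyl)propyl]-4-methoxyphenyl](4-hydroxyphenyl)methanone | COc1cc(O)c(C(=O)c2ccc(O)cc2)cc1CCCc1ccc(O)cc1 | target

**Totals**

Total step count: 8. Longest linear sequence: 8 steps (from 1 to 17).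

**Steps most likely to fail**

Step 6. Under amine and then hydroxide the aldehyde may condense with itself faster than it adds to methyl vinyl ketone, the vinyl ketone may oligomerise, and the keto aldehyde may undergo retro-Michael cleavage before the ring closes. The fallback gives up the annulation and brings ring C in as a finished arene. It sets out from bromide 6 and from Grignard reagent 4. Allylation of 4 with allyl bromide in THF at 0 °C to rt should give 1-allyl-4-(benzyloxy)benzene F1. Hydroboration of F1 with 9-BBN-H in THF should give 9-[3-(4-(benzyloxy)phenyl)propyl]-9-borabicyclo[3.3.1]nonane F2. B-alkyl Suzuki coupling of F2 with 6 under the conditions of step 4 should give [2-(benzyloxy)-5-[3-(4-(benzyloxy)phenyl)propyl]-4-methoxyphenyl][4-(benzyloxy)phenyl]methanone F3. Hydrogenolysis of the three benzyl ethers of F3 (H2, Pd/C, EtOAc) comes back to the route at target 17.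

Step 7. The palladium catalyst may aggregate to inactive metal before conversion is complete, or oxidation may stray to the benzylic CH2 groups of the chain. The fallback replaces catalytic dehydrogenation by a stoichiometric selenoxide elimination and sets out from enone 14. Kinetic deprotonation at C6 with LiN(SiMe3)2 in THF at −78 °C (a base that cannot transfer hydride to the benzophenone) and trapping with PhSeCl should give 4-{3-[4-(benzyloxy)-5-(4-(benzyloxy)benzoyl)-2-methoxyphenyl]propyl}-6-(phenylselanyl)cyclohex-2-en-1-one F4. Oxidation of F4 with aqueous H2O2 in CH2Cl2/pyridine at 0 °C should induce syn-elimination to dienone 15, which tautomerises, and the fallback comes back to the route at phenol 16.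

Step 8. Once the benzyl groups are off, hydrogenation may go on to reduce the diaryl ketone to the benzhydrol and the diarylmethane, or cleavage of the hindered ortho benzyl ether may lag behind. The fallback replaces hydrogenolysis by Lewis-acid debenzylation and sets out from 16. BCl3 with pentamethylbenzene as cation scavenger in CH2Cl2 at −78 °C should cleave both benzyl aryl ethers while the methyl ether, which is not chelated to the carbonyl, survives. It comes back to the route at target 17 and makes no new compound (F0).

**Further compounds**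

F1 | step 6 | 1-allyl-4-(benzyloxy)benzene | C=CCc1ccc(OCc2ccccc2)cc1
F2 | step 6 | 9-[3-(4-(benzyloxy)phenyl)propyl]-9-borabicyclo[3.3.1]nonane | c1ccc(COc2ccc(CCCB3C4CCCC3CCC4)cc2)cc1
F3 | step 6 | [2-(benzyloxy)-5-[3-(4-(benzyloxy)phenyl)propyl]-4-methoxyphenyl][4-(benzyloxy)phenyl]methanone | COc1cc(OCc2ccccc2)c(C(=O)c2ccc(OCc3ccccc3)cc2)cc1CCCc1ccc(OCc2ccccc2)cc1
F4 | step 7 | 4-{3-[4-(benzyloxy)-5-(4-(benzyloxy)benzoyl)-2-methoxyphenyl]propyl}-6-(phenylselanyl)cyclohex-2-en-1-one, mixture of diastereomers | O=C1C=CC(CCCc2cc(C(=O)c3ccc(OCc4ccccc4)cc3)c(OCc3ccccc3)cc2OC)CC1[Se]c1ccccc1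
F0 | step 8 | none | none
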